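**Remark:** Chromanone numbering is used (O1, C2, C3, C4, C4a, C5–C8, C8a; ring A = benzene ring, ring B = dihydropyranone ring). The SMILES is read as the cis-2,3-dimethylchroman-4-one (2R,3S) with an (S)-configured C3 of the hexanoate chain.

## Retrosynthetic overview

1. Ring A is bought as 5-fluororesorcinol. Ring B is the only ring made, and it is made last, in the key step; the final step only removes the two MOM ethers on O5 and O7.
2. Ring B is cut at O1–C8a and C2–C3 into acetaldehyde and the Z-enol silane of an ortho-fluoroaryl ethyl ketone. Forward, an enantioselective syn Mukaiyama aldol is followed in the same pot by fluoride-relayed ring closure at C8a, a formal hetero-Diels–Alder reaction across an aromatic C–F bond.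
3. The enabling feature is the C4 carbonyl on C4a, ortho to C8a of ring A. It makes C3 a carbon nucleophile (as the enol silane) and C8a an electrophile (C8a=C4a–C4=O is a vinylogous acyl position). The ring A oxygens on C5 and C7 are meta to C8a and do not cancel this activation.
4. The C8 side chain comes from a Negishi coupling with a Z-enol triflate, and its stereocentre from a copper hydride 1,4-reduction. The enol silane masks the ketone through both steps.
5. The three carbon substituents of ring A (prenyl, propanoyl, side chain) are placed by three successive directed metalations of the bis-MOM ether of 5-fluororesorcinol.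

Key step: step 8

## Route

Step 1
Reactants: 1 5-fluorobenzene-1,3-diol
Product: 2 1-fluoro-3,5-bis(methoxymethoxy)benzene
Conditions: NaH, MOMCl, DMF, 0 °C → rt
Reagents that add atoms: chloromethyl methyl ether (MOMCl), COCCl
Why: Double Williamson O-alkylation of the bis-phenoxide (acetal protection), which also installs the two chelating groups that steer the metalations of steps 2, 3 and 6.

Step 2
Reactants: 2 1-fluoro-3,5-bis(methoxymethoxy)benzene; 3 1-bromo-3-methylbut-2-ene (prenyl bromide)
Product: 5 5-fluoro-1,3-bis(methoxymethoxy)-2-(3-methylbut-2-en-1-yl)benzene, via aryllithium 4 (not isolated)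
Conditions: n-BuLi, THF, 0 °C; then CuBr·SMe2 (10 mol%), 3, −78 °C → rt
Reagents that add atoms: none
Why: Directed ortho-metalation under coordination control should remove the C–H flanked by both chelating OMOM groups (the resulting aryllithium has no ortho fluorine and is stable at 0 °C), and copper-catalysed SN2 allylation with prenyl bromide then gives the linear prenyl arene.

Step 3
Reactants: 5 5-fluoro-1,3-bis(methoxymethoxy)-2-(3-methylbut-2-en-1-yl)benzene; 6 N-methoxy-N-methylpropanamide
Product: 8 1-[6-fluoro-2,4-bis(methoxymethoxy)-3-(3-methylbut-2-en-1-yl)phenyl]propan-1-one, via aryllithium 7 (not isolated)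
Conditions: s-BuLi, THF, −78 °C; then 6, −78 °C; AcOH quench at −78 °C
Reagents that add atoms: none
Why: Directed ortho-metalation at the only ring C–H type left (two equivalent positions, each acidified by an adjacent F and OMOM), held at −78 °C so that the ortho-fluoro aryllithium does not lose LiF, followed by a Weinreb ketone synthesis whose chelated tetrahedral adduct prevents over-addition.

Step 4
Reactants: 8 1-[6-fluoro-2,4-bis(methoxymethoxy)-3-(3-methylbut-2-en-1-yl)phenyl]propan-1-one
Product: 9 triethyl({(1Z)-1-[6-fluoro-2,4-bis(methoxymethoxy)-3-(3-methylbut-2-en-1-yl)phenyl]prop-1-en-1-yl}oxy)silane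
Conditions: Et3SiOTf, Et3N, CH2Cl2, 0 °C
Reagents that add atoms: triethylsilyl trifluoromethanesulfonate (Et3SiOTf), CC[Si](CC)(CC)OS(=O)(=O)C(F)(F)F
Why: Soft enolisation (silyl triflate and amine) should give the thermodynamically favoured Z-enol silane, which masks the ketone against the amide base of step 6 and the copper hydride of step 7 and is the carbon nucleophile of step 8.

Step 5
Reactants: 10 methyl 3-oxohexanoate
Product: 11 methyl (2Z)-3-{[(trifluoromethyl)sulfonyl]oxy}hex-2-enoate
Conditions: Tf2O, aq. LiOH, toluene, 5 °C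
Reagents that add atoms: trifluoromethanesulfonic anhydride (Tf2O), O=S(=O)(OS(=O)(=O)C(F)(F)F)C(F)(F)F
Why: Enol triflate formation from the chelated lithium Z-enolate of the β-keto ester under biphasic aqueous LiOH conditions, which should fix the Z geometry (OTf cis to the ester).

Step 6
Reactants: 9 triethyl({(1Z)-1-[6-fluoro-2,4-bis(methoxymethoxy)-3-(3-methylbut-2-en-1-yl)phenyl]prop-1-en-1-yl}oxy)silane; 11 methyl (2Z)-3-{[(trifluoromethyl)sulfonyl]oxy}hex-2-enoate
Product: 13 methyl (2Z)-3-{2-fluoro-4,6-bis(methoxymethoxy)-5-(3-methylbut-2-en-1-yl)-3-[(1Z)-1-(triethylsilyloxy)prop-1-en-1-yl]phenyl}hex-2-enoate, via arylzinc chloride 12 (not isolated)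
Conditions: ZnCl2·2LiCl, LiTMP (lithium 2,2,6,6-tetramethylpiperidide), THF, −78 °C → rt; then 11, Pd(OAc)2 (2 mol%), SPhos (4 mol%), THF, 40 °C
Reagents that add atoms: none
Why: Deprotonative metalation of the last ring C–H (between F and OMOM) by the hindered amide with in situ trapping by ZnCl2, which forestalls LiF loss, followed by Negishi cross-coupling with the enol triflate, which should proceed with retention of the Z geometry and leave the enol silane, MOM ethers and prenyl group untouched.

Step 7
Reactants: 13 methyl (2Z)-3-{2-fluoro-4,6-bis(methoxymethoxy)-5-(3-methylbut-2-en-1-yl)-3-[(1Z)-1-(triethylsilyloxy)prop-1-en-1-yl]phenyl}hex-2-enoate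
Product: 14 methyl (3S)-3-{2-fluoro-4,6-bis(methoxymethoxy)-5-(3-methylbut-2-en-1-yl)-3-[(1Z)-1-(triethylsilyloxy)prop-1-en-1-yl]phenyl}hexanoate
Conditions: Cu(OAc)2·H2O (3 mol%), (R)-DTBM-SEGPHOS (3 mol%), (EtO)2MeSiH, t-BuOH, toluene, rt
Reagents that add atoms: none
Why: Copper hydride-catalysed asymmetric 1,4-reduction of a β-aryl-β-alkyl enoate, in which the bisphosphine ligand is expected (sense assigned by analogy with simpler Z-β-aryl enoates) to direct hydride to the Re face of C3 and so set the (S) centre, while the isolated prenyl alkene, the enol silane and the aryl fluoride are not reduced.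

Step 8
Reactants: 14 methyl (3S)-3-{2-fluoro-4,6-bis(methoxymethoxy)-5-(3-methylbut-2-en-1-yl)-3-[(1Z)-1-(triethylsilyloxy)prop-1-en-1-yl]phenyl}hexanoate; 15 acetaldehyde
Product: 17 methyl (3S)-3-[(2R,3S)-5,7-bis(methoxymethoxy)-2,3-dimethyl-6-(3-methylbut-2-en-1-yl)-4-oxo-3,4-dihydro-2H-chromen-8-yl]hexanoate, via syn-aldol triethylsilyl ether 16 (not isolated)
Conditions: acyloxyborane from (2S,3S)-2-O-(2,6-diisopropoxybenzoyl)tartaric acid and BH3·THF (20 mol%), 15 (2 equiv), EtCN, −78 °C; then n-Bu4N[Ph3SiF2] (40 mol%, in excess over boron), THF, −78 → 0 °C; pH 7 buffer quench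
Reagents that add atoms: none
Why: Proposed new method: a formal hetero-Diels–Alder annulation across an aromatic C–F bond, in which the chiral acyloxyborane first catalyses a Mukaiyama aldol addition of the enol silane carbon C3 of 14 to boron-bound acetaldehyde (C3–C2 bond, silyl transfer to the new oxygen gives 16), and added fluoride then frees the C2 alkoxide, which attacks C8a ortho to the C4 carbonyl and expels fluoride through a Meisenheimer enolate (O1–C8a bond); the fluoride set free cleaves the next silyl ether, so fluoride is a chain carrier and Et3SiF the only by-product. The closest known reaction types are the acyloxyborane-catalysed syn-selective Mukaiyama aldol of aryl ethyl ketone enol silanes, the fluoride-catalysed substitution of carbonyl-activated aryl fluorides by silyl ethers, and the Danishefsky diene–aldehyde cyclocondensation, in which OMe plays the part taken here by F. Ring B closes by a 6-endo-trig addition–elimination at C8a, the C8a=C4a–C4=O unit acting as a vinylogous acyl fluoride. C2 (R) is set by catalyst control (attack on the si face of the bound aldehyde, taken to be the face left open by the (2S,3S)-tartrate-derived catalyst) and C3 (S) by the open, antiperiplanar transition state that gives the syn aldol whatever the enol geometry; both survive ring closure because O1 keeps its bond to C2, so syn aldol becomes cis-2,3-dimethyl. The step needs site selectivity in the substitution (only F, ortho to the carbonyl, is a leaving group) and stereochemical integrity at the base-labile C3, which low temperature, substoichiometric fluoride and a buffered quench are meant to secure.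

Step 9
Reactants: 17 methyl (3S)-3-[(2R,3S)-5,7-bis(methoxymethoxy)-2,3-dimethyl-6-(3-methylbut-2-en-1-yl)-4-oxo-3,4-dihydro-2H-chromen-8-yl]hexanoate
Product: 18 methyl (3S)-3-[(2R,3S)-5,7-dihydroxy-2,3-dimethyl-6-(3-methylbut-2-en-1-yl)-4-oxo-3,4-dihydro-2H-chromen-8-yl]hexanoate
Conditions: HCl (0.5 M in MeOH), 0 °C → rt; cold aq. NaHCO3 before concentration
Reagents that add atoms: none
Why: Acid-catalysed acetal exchange with methanol releases both phenols with dimethoxymethane as the leaving fragment, and dilute acid at or below room temperature with a cold bicarbonate quench is meant to spare the prenyl group, the cis C3 centre and the open hydroxy ester (no lactonisation); no stereocentre is touched.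

## Compound list

1 | 5-fluorobenzene-1,3-diol | Oc1cc(O)cc(F)c1 | starting material
2 | 1-fluoro-3,5-bis(methoxymethoxy)benzene | COCOc1cc(F)cc(OCOC)c1 | intermediate
3 | 1-bromo-3-methylbut-2-ene | CC(C)=CCBr | starting material
4 | [4-fluoro-2,6-bis(methoxymethoxy)phenyl]lithium | [Li]c1c(OCOC)cc(F)cc1OCOC | intermediate
5 | 5-fluoro-1,3-bis(methoxymethoxy)-2-(3-methylbut-2-en-1-yl)benzene | COCOc1cc(F)cc(OCOC)c1CC=C(C)C | intermediate
6 | N-methoxy-N-methylpropanamide | CCC(=O)N(C)OC | starting material
7 | [6-fluoro-2,4-bis(methoxymethoxy)-3-(3-methylbut-2-en-1-yl)phenyl]lithium | [Li]c1c(F)cc(OCOC)c(CC=C(C)C)c1OCOC | intermediate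
8 | 1-[6-fluoro-2,4-bis(methoxymethoxy)-3-(3-methylbut-2-en-1-yl)phenyl]propan-1-one | CCC(=O)c1c(F)cc(OCOC)c(CC=C(C)C)c1OCOC | intermediate
9 | triethyl({(1Z)-1-[6-fluoro-2,4-bis(methoxymethoxy)-3-(3-methylbut-2-en-1-yl)phenyl]prop-1-en-1-yl}oxy)silane | C/C=C(\O[Si](CC)(CC)CC)c1c(F)cc(OCOC)c(CC=C(C)C)c1OCOC | intermediate
10 | methyl 3-oxohexanoate | CCCC(=O)CC(=O)OC | starting material
11 | methyl (2Z)-3-{[(trifluoromethyl)sulfonyl]oxy}hex-2-enoate | CCC/C(OS(=O)(=O)C(F)(F)F)=C/C(=O)OC | intermediate
12 | chloro{2-fluoro-4,6-bis(methoxymethoxy)-5-(3-methylbut-2-en-1-yl)-3-[(1Z)-1-(triethylsilyloxy)prop-1-en-1-yl]phenyl}zinc | Cl[Zn]c1c(F)c(/C(O[Si](CC)(CC)CC)=C/C)c(OCOC)c(CC=C(C)C)c1OCOC | intermediate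
13 | methyl (2Z)-3-{2-fluoro-4,6-bis(methoxymethoxy)-5-(3-methylbut-2-en-1-yl)-3-[(1Z)-1-(triethylsilyloxy)prop-1-en-1-yl]phenyl}hex-2-enoate | CCC/C(=C/C(=O)OC)c1c(F)c(/C(O[Si](CC)(CC)CC)=C/C)c(OCOC)c(CC=C(C)C)c1OCOC | intermediate
14 | methyl (3S)-3-{2-fluoro-4,6-bis(methoxymethoxy)-5-(3-methylbut-2-en-1-yl)-3-[(1Z)-1-(triethylsilyloxy)prop-1-en-1-yl]phenyl}hexanoate | CCC[C@@H](CC(=O)OC)c1c(F)c(/C(O[Si](CC)(CC)CC)=C/C)c(OCOC)c(CC=C(C)C)c1OCOC | intermediate
15 | acetaldehyde | CC=O | starting material
16 | methyl (3S)-3-{2-fluoro-4,6-bis(methoxymethoxy)-5-(3-methylbut-2-en-1-yl)-3-[(2S,3R)-2-methyl-3-(triethylsilyloxy)butanoyl]phenyl}hexanoate | CCC[C@@H](CC(=O)OC)c1c(F)c(C(=O)[C@@H](C)[C@@H](C)O[Si](CC)(CC)CC)c(OCOC)c(CC=C(C)C)c1OCOC | intermediate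
17 | methyl (3S)-3-[(2R,3S)-5,7-bis(methoxymethoxy)-2,3-dimethyl-6-(3-methylbut-2-en-1-yl)-4-oxo-3,4-dihydro-2H-chromen-8-yl]hexanoate | CCC[C@@H](CC(=O)OC)c1c(OCOC)c(CC=C(C)C)c(OCOC)c2c1O[C@H](C)[C@H](C)C2=O | intermediate
18 | methyl (3S)-3-[(2R,3S)-5,7-dihydroxy-2,3-dimethyl-6-(3-methylbut-2-en-1-yl)-4-oxo-3,4-dihydro-2H-chromen-8-yl]hexanoate | CCC[C@@H](CC(=O)OC)c1c(O)c(CC=C(C)C)c(O)c2c1O[C@H](C)[C@H](C)C2=O | target

## Step count and risks

Total step count: 9. Longest linear sequence: 8 (steps 1–4 and 6–9; step 5 makes the coupling partner 11).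

**Step 8 (Proposed new method).** The aldol catalyst may turn over poorly with the triethylsilyl group. In the fluoride stage, retro-aldol cleavage, β-elimination or epimerisation at C3 may outrun ring closure while boron holds back part of the fluoride. The fallback separates the two bond formations and uses known reactions only. It sets out from 14: mild hydrolysis of the enol silane (AcOH–THF–H2O, rt) should give the ketone methyl (3S)-3-[2-fluoro-4,6-bis(methoxymethoxy)-5-(3-methylbut-2-en-1-yl)-3-propanoylphenyl]hexanoate F1. A stoichiometric boron aldol reaction follows (diisopinocampheylboron triflate of the antipode that directs the Z-enol borinate to the si face of acetaldehyde, i-Pr2NEt, CH2Cl2, −78 °C; acetaldehyde; buffered H2O2 work-up). It should give the free syn aldol methyl (3S)-3-{2-fluoro-3-[(2S,3R)-3-hydroxy-2-methylbutanoyl]-4,6-bis(methoxymethoxy)-5-(3-methylbut-2-en-1-yl)phenyl}hexanoate F2. Irreversible deprotonation with KHMDS (1.05 equiv, THF, −78 → −20 °C) then closes ring B by intramolecular substitution of fluoride. The fallback returns to the route at 17.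

**Step 6.** Deprotonation may be incomplete or misdirected (lateral metalation at the prenyl CH2), and the doubly ortho-substituted arylzinc may couple slowly, with loss of alkene geometry. The fallback replaces cross-coupling and hydride reduction by formylation, olefination and conjugate addition, and moves the stereo-defining event to the last of these. It sets out from 9: lithiation with LiTMP (THF, −78 °C, no zinc salt) should give {2-fluoro-4,6-bis(methoxymethoxy)-5-(3-methylbut-2-en-1-yl)-3-[(1Z)-1-(triethylsilyloxy)prop-1-en-1-yl]phenyl}lithium F3. An immediate DMF quench should give 2-fluoro-4,6-bis(methoxymethoxy)-5-(3-methylbut-2-en-1-yl)-3-[(1Z)-1-(triethylsilyloxy)prop-1-en-1-yl]benzaldehyde F4. Horner–Wadsworth–Emmons olefination (trimethyl phosphonoacetate, LiCl, DBU, MeCN) should give methyl (2E)-3-{2-fluoro-4,6-bis(methoxymethoxy)-5-(3-methylbut-2-en-1-yl)-3-[(1Z)-1-(triethylsilyloxy)prop-1-en-1-yl]phenyl}prop-2-enoate F5. Copper-catalysed asymmetric conjugate addition of n-PrMgBr (CuBr·SMe2, Tol-BINAP of the antipode that gives the 3S centre, t-BuOMe, −75 °C) then returns to the route at 14; compound 13 and step 7 are bypassed.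

**Step 2.** The first lithiation may show poor site selectivity (attack at a C–H next to fluorine, followed by LiF loss to an aryne), and the allylation may give some SN2′ product. The fallback fixes the site with a halogen. It sets out from 1: iodination between the two hydroxyl groups (I2, NaHCO3, H2O, 0 °C) should give 5-fluoro-2-iodobenzene-1,3-diol F6. Protection (NaH, MOMCl, DMF) should give 5-fluoro-2-iodo-1,3-bis(methoxymethoxy)benzene F7. Iodine–lithium exchange (n-BuLi, THF, −78 °C) gives the aryllithium 4 at a defined position, and prenylation as in step 2 returns to the route at 5.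

## Further compounds

F1 | step 8 | methyl (3S)-3-[2-fluoro-4,6-bis(methoxymethoxy)-5-(3-methylbut-2-en-1-yl)-3-propanoylphenyl]hexanoate | CCC[C@@H](CC(=O)OC)c1c(F)c(C(=O)CC)c(OCOC)c(CC=C(C)C)c1OCOC
F2 | step 8 | methyl (3S)-3-{2-fluoro-3-[(2S,3R)-3-hydroxy-2-methylbutanoyl]-4,6-bis(methoxymethoxy)-5-(3-methylbut-2-en-1-yl)phenyl}hexanoate | CCC[C@@H](CC(=O)OC)c1c(F)c(C(=O)[C@@H](C)[C@@H](C)O)c(OCOC)c(CC=C(C)C)c1OCOC
F3 | step 6 | {2-fluoro-4,6-bis(methoxymethoxy)-5-(3-methylbut-2-en-1-yl)-3-[(1Z)-1-(triethylsilyloxy)prop-1-en-1-yl]phenyl}lithium | [Li]c1c(F)c(/C(O[Si](CC)(CC)CC)=C/C)c(OCOC)c(CC=C(C)C)c1OCOC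
F4 | step 6 | 2-fluoro-4,6-bis(methoxymethoxy)-5-(3-methylbut-2-en-1-yl)-3-[(1Z)-1-(triethylsilyloxy)prop-1-en-1-yl]benzaldehyde | O=Cc1c(F)c(/C(O[Si](CC)(CC)CC)=C/C)c(OCOC)c(CC=C(C)C)c1OCOC
F5 | step 6 | methyl (2E)-3-{2-fluoro-4,6-bis(methoxymethoxy)-5-(3-methylbut-2-en-1-yl)-3-[(1Z)-1-(triethylsilyloxy)prop-1-en-1-yl]phenyl}prop-2-enoate | COC(=O)/C=C/c1c(F)c(/C(O[Si](CC)(CC)CC)=C/C)c(OCOC)c(CC=C(C)C)c1OCOC
F6 | step 2 | 5-fluoro-2-iodobenzene-1,3-diol | Oc1cc(F)cc(O)c1I
F7 | step 2 | 5-fluoro-2-iodo-1,3-bis(methoxymethoxy)benzene | COCOc1cc(F)cc(OCOC)c1I
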